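**Plan**
- Numbering used below: ring C1 (angelate oxygen), C2, C3 (methyl), C4 (free hydroxyl), C5, C6 (side chain); side chain C7 (methyl-bearing) to C11.
- Retrosynthesis: the oxygen groups are adjusted last (O4 silyl ether, O1 acetate to angelate, O9 acetate). C9–C10 is cut to an alkenyl Grignard reagent and a Weinreb amide. A formyl group is put back on C5 and C2=C3 is restored as an alkene. Then C4–C5 and C1–C6 are cut together.
- Enabling feature: the only ring is a cyclohexane with cis oxygens on C1 and C4 flanking C2–C3(Me). With C2=C3 as an alkene this is the retron of a [4+2] cycloaddition between a 1,4-dioxygenated diene (C1–C4; OAc on C1, OTBS on C4) and the C5=C6 alkene of an (E)-enal, whose formyl group on C5 is a removable activator.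
- Forward: (S)-citronellic acid gives the enal (3 steps) and a C5 acetoxy enal gives the diene (1 step). The cycloaddition builds the ring, followed by hydrogenation, decarbonylation, Grignard addition, angeloylation, ketone reduction, acetylation and desilylation.
- Stereochemistry: C7 comes from citronellic acid. C1, C4 and C6 come from the amine-catalysed endo cycloaddition ((E,E)-diene, (E)-enal, catalyst-controlled face). C3 comes from hydrogenation anti to the oxygen-bearing face, C9 from Corey–Bakshi–Shibata reduction, and the (Z)-alkene from angelic acid.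

Key step: step 5

Remark: compounds 1, 7, 14 and 16 are taken as bought, and diene 8 is used without separation of geometric isomers.

Step 1
Reactants: 1 (S)-citronellic acid [(3S)-3,7-dimethyloct-6-enoic acid]
Product: 3 (3S)-N-methoxy-N,3,7-trimethyloct-6-enamide, via acyl imidazole 2 (not isolated)
Conditions: CDI, CH2Cl2, rt; then MeNH(OMe)·HCl, rt
Reagents that add atoms: N,O-dimethylhydroxylamine hydrochloride, CNOC.Cl
Why: Amide formation through the acyl imidazole (CDI activation) stores C9 as a Weinreb amide, which should pass unchanged through the oxidations and the cycloaddition; C7, beta to the carbonyl, is not touched.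

Step 2
Reactants: 3 (3S)-N-methoxy-N,3,7-trimethyloct-6-enamide
Product: 5 (3S)-N-methoxy-N,3-dimethyl-6-oxohexanamide, via ozonide 4 (not isolated)
Conditions: O3, CH2Cl2, −78 °C; then PPh3, −78 °C to rt
Reagents that add atoms: ozone, O=[O+][O-]
Why: Ozonolysis with reductive work-up cleaves the only alkene to the aldehyde and leaves the amide and C7 alone.

Step 3
Reactants: 5 (3S)-N-methoxy-N,3-dimethyl-6-oxohexanamide
Product: 6 (3R,4E)-N-methoxy-N,3-dimethyl-6-oxohex-4-enamide
Conditions: IBX, 4-methoxypyridine N-oxide, DMSO, rt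
Reagents that add atoms: none
Why: IBX dehydrogenation of an aldehyde through its enol should give the (E)-enal; the N-oxide complex allows room temperature, which should limit further oxidation at the tertiary gamma carbon C7, and no base is present that could epimerise it.

Step 4
Reactants: 7 (2E)-4-acetoxy-2-methylbut-2-enal
Product: 8 (1E,3E)-4-[(tert-butyldimethylsilyl)oxy]-3-methylbuta-1,3-dien-1-yl acetate
Conditions: TBSOTf, Et3N, Et2O, 0 °C
Reagents that add atoms: tert-butyldimethylsilyl trifluoromethanesulfonate, CC(C)(C)[Si](C)(C)OS(=O)(=O)C(F)(F)F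
Why: Silyl dienol ether formation by O-silylation and gamma-deprotonation of an enal should give mainly the (1E,3E)-diene from the s-trans enal with the acetoxy group anti; any (Z)-isomer cannot become s-cis and is a spectator in step 5.

Step 5
Reactants: 6 (3R,4E)-N-methoxy-N,3-dimethyl-6-oxohex-4-enamide; 8 (1E,3E)-4-[(tert-butyldimethylsilyl)oxy]-3-methylbuta-1,3-dien-1-yl acetate
Product: 11 (1S,4R,5R,6R)-4-[(tert-butyldimethylsilyl)oxy]-5-formyl-6-[(2R)-4-[methoxy(methyl)amino]-4-oxobutan-2-yl]-3-methylcyclohex-2-en-1-yl acetate, via iminium ion 9 (not isolated), via cycloadduct iminium ion 10 (not isolated)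
Conditions: 8 (2 equiv), (5S)-5-benzyl-2,2,3-trimethylimidazolidin-4-one·CF3CO2H (20 mol %), MeCN, H2O (3 equiv), −20 °C
Reagents that add atoms: water, O
Why: The secondary amine condenses with 6 to the (E)-iminium ion 9, whose lowered LUMO should undergo a concerted, asynchronous [4+2] cycloaddition with the electron-rich diene 8 (bond C1–C6 ahead of bond C4–C5), and hydrolysis of the cycloadduct iminium ion 10 gives 11 and returns the amine. The closest known reaction type is the imidazolidinone-catalysed Diels–Alder reaction of enals with acyclic 1-oxygenated dienes such as 1-acetoxybutadiene. The cyclohexene, the only ring of the target, is closed by intermolecular suprafacial [4+2] addition through the endo transition state, both new bonds ending on oxygen-bearing carbons. C1 and C4 become cis because both oxygens are (E) on the diene, C5 and C6 become trans because the enal is (E), the endo position of the iminium group puts the formyl group cis to both oxygens and so the side chain on C6 trans to them, and the absolute sense follows from the benzyl group of the (5S)-catalyst, which shields the Si face of C6 so that C1 adds to its Re face, the same sense as in the known cycloadditions of this catalyst, while C7 is a spectator. The step needs regio-, endo and face selectivity: the regiochemistry is secured in the substrate by the silyloxy group on C4, the strongest donor, which makes C1 (the gamma carbon of the silyl dienol ether) the nucleophilic terminus that meets the electrophilic beta carbon C6 and should override the weaker opposite bias of the C3 methyl and C1 acetoxy groups.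

Step 6
Reactants: 11 (1S,4R,5R,6R)-4-[(tert-butyldimethylsilyl)oxy]-5-formyl-6-[(2R)-4-[methoxy(methyl)amino]-4-oxobutan-2-yl]-3-methylcyclohex-2-en-1-yl acetate
Product: 12 (1R,2R,3R,4S,5S)-4-[(tert-butyldimethylsilyl)oxy]-3-formyl-2-[(2R)-4-[methoxy(methyl)amino]-4-oxobutan-2-yl]-5-methylcyclohexyl acetate
Conditions: H2 (1 atm), 5% Rh on Al2O3, EtOAc, rt
Reagents that add atoms: none
Why: Heterogeneous hydrogenation should add H2 syn to the face of C2=C3 opposite to the acetoxy (C1), silyloxy (C4) and formyl (C5) groups, which all stand on one face, so the C3 methyl ends cis to the C4 oxygen; rhodium on alumina at low pressure is chosen to spare the allylic C–O bonds and the aldehyde.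

Step 7
Reactants: 12 (1R,2R,3R,4S,5S)-4-[(tert-butyldimethylsilyl)oxy]-3-formyl-2-[(2R)-4-[methoxy(methyl)amino]-4-oxobutan-2-yl]-5-methylcyclohexyl acetate
Product: 13 (1R,2S,4R,5S)-4-[(tert-butyldimethylsilyl)oxy]-2-[(2R)-4-[methoxy(methyl)amino]-4-oxobutan-2-yl]-5-methylcyclohexyl acetate
Conditions: RhCl(PPh3)3 (1.1 equiv), toluene, 110 °C
Reagents that add atoms: none
Why: Tsuji–Wilkinson decarbonylation (insertion of monovalent rhodium into the formyl C–H bond, loss of CO to the metal, C–H reductive elimination) removes the activating group and leaves C5 as CH2; the stereocentre lost at C5 needs no control, and the esters, amide and silyl ether are inert.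

Step 8
Reactants: 13 (1R,2S,4R,5S)-4-[(tert-butyldimethylsilyl)oxy]-2-[(2R)-4-[methoxy(methyl)amino]-4-oxobutan-2-yl]-5-methylcyclohexyl acetate; 14 2-methylprop-1-enylmagnesium bromide
Product: 15 (6R)-6-[(1S,2R,4S,5R)-5-[(tert-butyldimethylsilyl)oxy]-2-hydroxy-4-methylcyclohexyl]-2-methylhept-2-en-4-one
Conditions: 14 (5 equiv), THF, 0 °C to rt; aq. NH4Cl
Reagents that add atoms: none
Why: Weinreb ketone synthesis: the alkenyl Grignard reagent adds once to the N-methoxy-N-methylamide and gives the enone on work-up, while the excess reagent cleaves the acetate by double addition and frees the C1 hydroxyl for step 9.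

Step 9
Reactants: 15 (6R)-6-[(1S,2R,4S,5R)-5-[(tert-butyldimethylsilyl)oxy]-2-hydroxy-4-methylcyclohexyl]-2-methylhept-2-en-4-one; 16 angelic acid [(2Z)-2-methylbut-2-enoic acid]
Product: 18 (1R,2S,4R,5S)-4-[(tert-butyldimethylsilyl)oxy]-5-methyl-2-[(2R)-6-methyl-4-oxohept-5-en-2-yl]cyclohexyl (2Z)-2-methylbut-2-enoate, via mixed anhydride 17 (not isolated)
Conditions: 16, 2,4,6-trichlorobenzoyl chloride, Et3N, toluene, rt; then 15, 80 °C
Reagents that add atoms: none
Why: Yamaguchi esterification with the preformed mixed anhydride in toluene and without a nucleophilic catalyst should acylate the equatorial C1 alcohol, the only free hydroxyl (its cyclic hemiketal with the C9 ketone reacts through the open form), and is the protocol known to keep the (Z)-geometry of angelates.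

Step 10
Reactants: 18 (1R,2S,4R,5S)-4-[(tert-butyldimethylsilyl)oxy]-5-methyl-2-[(2R)-6-methyl-4-oxohept-5-en-2-yl]cyclohexyl (2Z)-2-methylbut-2-enoate
Product: 19 (1R,2S,4R,5S)-4-[(tert-butyldimethylsilyl)oxy]-2-[(2R,4R)-4-hydroxy-6-methylhept-5-en-2-yl]-5-methylcyclohexyl (2Z)-2-methylbut-2-enoate
Conditions: (S)-2-methyl-CBS-oxazaborolidine (0.5 equiv), catecholborane, toluene, −78 °C
Reagents that add atoms: none
Why: Corey–Bakshi–Shibata reduction: with the (S)-oxazaborolidine the alkenyl group acts as the large substituent and the CH2 group as the small one, so 1,2-hydride delivery should give the (R)-allylic alcohol at C9, and catecholborane at low temperature leaves the esters and alkenes alone.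

Step 11
Reactants: 19 (1R,2S,4R,5S)-4-[(tert-butyldimethylsilyl)oxy]-2-[(2R,4R)-4-hydroxy-6-methylhept-5-en-2-yl]-5-methylcyclohexyl (2Z)-2-methylbut-2-enoate
Product: 20 (1R,2S,4R,5S)-2-[(2R,4R)-4-acetoxy-6-methylhept-5-en-2-yl]-4-[(tert-butyldimethylsilyl)oxy]-5-methylcyclohexyl (2Z)-2-methylbut-2-enoate
Conditions: Ac2O, pyridine, DMAP (cat.), CH2Cl2, 0 °C
Reagents that add atoms: acetic anhydride, CC(=O)OC(C)=O
Why: DMAP-catalysed acetylation of the only free hydroxyl (C9) proceeds with retention, since the C–O bond is not broken.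

Step 12
Reactants: 20 (1R,2S,4R,5S)-2-[(2R,4R)-4-acetoxy-6-methylhept-5-en-2-yl]-4-[(tert-butyldimethylsilyl)oxy]-5-methylcyclohexyl (2Z)-2-methylbut-2-enoate
Product: 21 (1R,2S,4R,5S)-2-[(2R,4R)-4-acetoxy-6-methylhept-5-en-2-yl]-4-hydroxy-5-methylcyclohexyl (2Z)-2-methylbut-2-enoate (CNP0237033.1)
Conditions: HF·pyridine, pyridine, THF, 0 °C to rt
Reagents that add atoms: none
Why: Fluoride cleavage of the silyl ether under pyridine-buffered conditions should free the axial C4 hydroxyl without harm to the angelate, the allylic acetate or the alkenes, and the 1,4-relation of O1 and O4 rules out acyl migration.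

**Compound list**
1 | (S)-citronellic acid, (3S)-3,7-dimethyloct-6-enoic acid | CC(C)=CCC[C@H](C)CC(=O)O | starting material
2 | (3S)-1-(1H-imidazol-1-yl)-3,7-dimethyloct-6-en-1-one (acyl imidazole) | CC(C)=CCC[C@H](C)CC(=O)n1ccnc1 | intermediate
3 | (3S)-N-methoxy-N,3,7-trimethyloct-6-enamide | CC(C)=CCC[C@H](C)CC(=O)N(C)OC | intermediate
4 | (3S)-5-(5,5-dimethyl-1,2,4-trioxolan-3-yl)-N-methoxy-N,3-dimethylpentanamide (ozonide, both epimers at the trioxolane carbon) | CC1(C)OOC(CC[C@H](C)CC(=O)N(C)OC)O1 | intermediate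
5 | (3S)-N-methoxy-N,3-dimethyl-6-oxohexanamide | O=CCC[C@H](C)CC(=O)N(C)OC | intermediate
6 | (3R,4E)-N-methoxy-N,3-dimethyl-6-oxohex-4-enamide | O=C/C=C/[C@H](C)CC(=O)N(C)OC | intermediate
7 | (2E)-4-acetoxy-2-methylbut-2-enal | CC(=O)OC/C=C(\C)C=O | starting material
8 | (1E,3E)-4-[(tert-butyldimethylsilyl)oxy]-3-methylbuta-1,3-dien-1-yl acetate | CC(=O)O/C=C/C(C)=C/O[Si](C)(C)C(C)(C)C | intermediate
9 | (5S)-5-benzyl-1-[(1E,2E,4R)-6-[methoxy(methyl)amino]-4-methyl-6-oxohex-2-en-1-ylidene]-2,2,3-trimethyl-4-oxoimidazolidin-1-ium trifluoroacetate (iminium ion of 6) | CON(C)C(=O)C[C@@H](C)/C=C/C=[N+]1\[C@@H](Cc2ccccc2)C(=O)N(C)C1(C)C.[O-]C(=O)C(F)(F)F | intermediate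
10 | iminium trifluoroacetate of 11 with (5S)-5-benzyl-2,2,3-trimethylimidazolidin-4-one (C=N+ in place of the formyl C=O) | CC(=O)O[C@@H]1C=C(C)[C@H](O[Si](C)(C)C(C)(C)C)[C@H](/C=[N+]2\[C@@H](Cc3ccccc3)C(=O)N(C)C2(C)C)[C@H]1[C@H](C)CC(=O)N(C)OC.[O-]C(=O)C(F)(F)F | intermediate
11 | (1S,4R,5R,6R)-4-[(tert-butyldimethylsilyl)oxy]-5-formyl-6-[(2R)-4-[methoxy(methyl)amino]-4-oxobutan-2-yl]-3-methylcyclohex-2-en-1-yl acetate | CC(=O)O[C@@H]1C=C(C)[C@H](O[Si](C)(C)C(C)(C)C)[C@H](C=O)[C@H]1[C@H](C)CC(=O)N(C)OC | intermediate
12 | (1R,2R,3R,4S,5S)-4-[(tert-butyldimethylsilyl)oxy]-3-formyl-2-[(2R)-4-[methoxy(methyl)amino]-4-oxobutan-2-yl]-5-methylcyclohexyl acetate | CC(=O)O[C@@H]1C[C@H](C)[C@H](O[Si](C)(C)C(C)(C)C)[C@H](C=O)[C@H]1[C@H](C)CC(=O)N(C)OC | intermediate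
13 | (1R,2S,4R,5S)-4-[(tert-butyldimethylsilyl)oxy]-2-[(2R)-4-[methoxy(methyl)amino]-4-oxobutan-2-yl]-5-methylcyclohexyl acetate | CC(=O)O[C@@H]1C[C@H](C)[C@H](O[Si](C)(C)C(C)(C)C)C[C@H]1[C@H](C)CC(=O)N(C)OC | intermediate
14 | 2-methylprop-1-enylmagnesium bromide | CC(C)=C[Mg]Br | starting material
15 | (6R)-6-[(1S,2R,4S,5R)-5-[(tert-butyldimethylsilyl)oxy]-2-hydroxy-4-methylcyclohexyl]-2-methylhept-2-en-4-one | O[C@@H]1C[C@H](C)[C@H](O[Si](C)(C)C(C)(C)C)C[C@H]1[C@H](C)CC(=O)C=C(C)C | intermediate
16 | angelic acid, (2Z)-2-methylbut-2-enoic acid | C/C=C(/C)C(=O)O | starting material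
17 | (2Z)-2-methylbut-2-enoic 2,4,6-trichlorobenzoic anhydride | C/C=C(/C)C(=O)OC(=O)c1c(Cl)cc(Cl)cc1Cl | intermediate
18 | (1R,2S,4R,5S)-4-[(tert-butyldimethylsilyl)oxy]-5-methyl-2-[(2R)-6-methyl-4-oxohept-5-en-2-yl]cyclohexyl (2Z)-2-methylbut-2-enoate | C/C=C(/C)C(=O)O[C@@H]1C[C@H](C)[C@H](O[Si](C)(C)C(C)(C)C)C[C@H]1[C@H](C)CC(=O)C=C(C)C | intermediate
19 | (1R,2S,4R,5S)-4-[(tert-butyldimethylsilyl)oxy]-2-[(2R,4R)-4-hydroxy-6-methylhept-5-en-2-yl]-5-methylcyclohexyl (2Z)-2-methylbut-2-enoate | C/C=C(/C)C(=O)O[C@@H]1C[C@H](C)[C@H](O[Si](C)(C)C(C)(C)C)C[C@H]1[C@H](C)C[C@H](C=C(C)C)O | intermediate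
20 | (1R,2S,4R,5S)-2-[(2R,4R)-4-acetoxy-6-methylhept-5-en-2-yl]-4-[(tert-butyldimethylsilyl)oxy]-5-methylcyclohexyl (2Z)-2-methylbut-2-enoate | C/C=C(/C)C(=O)O[C@@H]1C[C@H](C)[C@H](O[Si](C)(C)C(C)(C)C)C[C@H]1[C@H](C)C[C@H](C=C(C)C)OC(C)=O | intermediate
21 | (1R,2S,4R,5S)-2-[(2R,4R)-4-acetoxy-6-methylhept-5-en-2-yl]-4-hydroxy-5-methylcyclohexyl (2Z)-2-methylbut-2-enoate (CNP0237033.1) | C/C=C(/C)C(=O)O[C@@H]1C[C@H](C)[C@H](O)C[C@H]1[C@H](C)C[C@H](C=C(C)C)OC(C)=O | target

**Step count**
Total steps: 12. Longest linear sequence: 11 (steps 1–3 and 5–12; step 4 is a one-step branch).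

**Steps most likely to fail**

Step 5. What may go wrong: the silyl dienol ether may be hydrolysed or protodesilylated in the wet, acidic medium, so that the reaction stops at open-chain conjugate adducts; face discrimination by the catalyst may be poor on this beta-branched enal; C7 may epimerise through a dienamine; the regiochemistry may erode because the C3 methyl opposes the silyloxy group. Fallback: the amine catalyst is given up, and 6 and 8 are heated without additive (toluene, 90 °C, trace of BHT). This neutral, anhydrous, concerted cycloaddition cannot hydrolyse the diene or epimerise C7, and the same orbital and endo preferences apply. Because 6 is a single enantiomer, the two endo adducts from the two faces of the enal are diastereomers and are separated by chromatography. The adduct of the wrong face, the diastereomeric endo adduct F1, is discarded. The fallback sets out from 6 and 8 and comes back at 11.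

Step 7. What may go wrong: the decarbonylation of the hindered secondary aldehyde may stall, or the rhodium alkyl intermediate may eliminate (loss of silanol from C4 or beta-hydride elimination) instead of forming the C–H bond. Fallback: the formyl carbon is removed by radical decarboxylation. Compound 12 is oxidised (Pinnick oxidation: NaClO2, NaH2PO4, 2-methylbut-2-ene, tBuOH/H2O) to the carboxylic acid F2. F2 is condensed with 2-mercaptopyridine N-oxide (DCC, CH2Cl2, dark) to the thiohydroxamate ester F3. Irradiation of F3 with visible light in the presence of tert-butanethiol (Barton decarboxylation) gives the C5 radical, which takes up hydrogen to give 13. The fallback sets out from 12 and comes back at 13.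

Step 6. What may go wrong: hydrogenolysis of the allylic C–O bonds, reduction of the formyl group, or insufficient face discrimination on the hindered trisubstituted alkene. Fallback: the order is inverted and the mechanism changed. Compound 11 is first decarbonylated (RhCl(PPh3)3, toluene, 110 °C) to the cyclohexene F4. F4 is then reduced by hydrogen-atom transfer (Mn(dpm)3 cat., PhSiH3, tert-butyl hydroperoxide, isopropanol, rt), a radical hydrogenation under thermodynamic control. It should place the C3 methyl equatorial, that is cis to the axial C4 silyloxy group, and give 13 directly. The fallback sets out from 11 and comes back at 13.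

**Further compounds**
F1 | step 5 | (1R,4S,5S,6S)-4-[(tert-butyldimethylsilyl)oxy]-5-formyl-6-[(2R)-4-[methoxy(methyl)amino]-4-oxobutan-2-yl]-3-methylcyclohex-2-en-1-yl acetate | CC(=O)O[C@H]1C=C(C)[C@@H](O[Si](C)(C)C(C)(C)C)[C@@H](C=O)[C@@H]1[C@H](C)CC(=O)N(C)OC
F2 | step 7 | (1R,2S,3S,5R,6R)-5-acetoxy-2-[(tert-butyldimethylsilyl)oxy]-6-[(2R)-4-[methoxy(methyl)amino]-4-oxobutan-2-yl]-3-methylcyclohexane-1-carboxylic acid | CC(=O)O[C@@H]1C[C@H](C)[C@H](O[Si](C)(C)C(C)(C)C)[C@H](C(=O)O)[C@H]1[C@H](C)CC(=O)N(C)OC
F3 | step 7 | 2-thioxopyridin-1(2H)-yl ester of F2 (Barton ester) | CC(=O)O[C@@H]1C[C@H](C)[C@H](O[Si](C)(C)C(C)(C)C)[C@H](C(=O)ON2C=CC=CC2=S)[C@H]1[C@H](C)CC(=O)N(C)OC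
F4 | step 6 | (1S,4R,6S)-4-[(tert-butyldimethylsilyl)oxy]-6-[(2R)-4-[methoxy(methyl)amino]-4-oxobutan-2-yl]-3-methylcyclohex-2-en-1-yl acetate | CC(=O)O[C@@H]1C=C(C)[C@H](O[Si](C)(C)C(C)(C)C)C[C@H]1[C@H](C)CC(=O)N(C)OC
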